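**Retrosynthetic overview**

- The plan rests on ring A (C1 = OMe carbon, C2 = CH, C3 = C–OH, C4 = bridge-bearing carbon, C5 = C–OH, C6 = acetyl carbon). Its acetyl at C6, between the C5 phenol and the C1 methyl ether, is the 3-acetyl-4-methoxy-2-pyrone pattern, and C4, between two phenols, is a ketone α-carbon placed between a ketone and a lactone carbonyl.
- Key disconnection: the C4–C5 bond of ring A, formed by methoxide opening of a 3-acetyl-4-methoxy-6-(2-arylethyl)-2-pyrone and Claisen recyclisation. Ring A is the only ring built; ring B is carried from 5-methoxyresorcinol.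
- The pyrone comes from triacetic acid lactone by dianion alkylation at the 6-methyl with the ring B benzylic chloride, then C3 acetylation and O-methylation.
- The chloride comes from 5-methoxyresorcinol by directed ortho-methylation between two OMOM groups, MOM-to-benzyl exchange, Vilsmeier–Haack formylation, reduction and chlorination.
- End game: hydrogenolysis of the benzyl ethers, then Friedel–Crafts acetylation of the single free carbon (C5') of ring B.

Key step: step 11

Remark: the target has no stereocentre; ring B is numbered C1' (bridge-bearing carbon), C2' (OH), C3' (CH3), C4' (OH), C5' (acetyl), C6' (OMe).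

**Route**

Step 1
Reactants: 1 5-methoxybenzene-1,3-diol (5-methoxyresorcinol)
Product: 2 1-methoxy-3,5-bis(methoxymethoxy)benzene
Conditions: MOMCl (2.5 equiv), i-Pr2NEt, CH2Cl2, 0 °C → rt
Reagents that add atoms: chloromethyl methyl ether, COCCl
Why: Williamson-type O-alkylation of both phenols by the reactive α-chloro ether under amine base should give the bis-MOM ether, which places two strong ortho-directing groups on either side of the future C3' carbon.

Step 2
Reactants: 2 1-methoxy-3,5-bis(methoxymethoxy)benzene
Product: 4 5-methoxy-1,3-bis(methoxymethoxy)-2-methylbenzene, via aryllithium 3 (not isolated)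
Conditions: n-BuLi (1.1 equiv), THF, 0 °C; then MeI, 0 °C → rt
Reagents that add atoms: iodomethane, CI
Why: Directed ortho-metalation should occur at the carbon between the two OMOM groups, where both acetal oxygens coordinate the base cooperatively and outrank the single OMe/OMOM pair, and the aryllithium is then methylated by SN2 on MeI.

Step 3
Reactants: 4 5-methoxy-1,3-bis(methoxymethoxy)-2-methylbenzene
Product: 5 5-methoxy-2-methylbenzene-1,3-diol
Conditions: conc. HCl (cat.), MeOH, 50 °C
Reagents that add atoms: none
Why: Acid-catalysed acetal exchange with methanol (MOM cleavage) should free both phenols as dimethoxymethane while the aryl methyl ether is untouched.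

Step 4
Reactants: 5 5-methoxy-2-methylbenzene-1,3-diol; 6 benzyl bromide
Product: 7 1,3-bis(benzyloxy)-5-methoxy-2-methylbenzene
Conditions: BnBr (2.3 equiv in all), K2CO3 (3 equiv), DMF, rt → 50 °C
Reagents that add atoms: benzyl bromide, BrCc1ccccc1
Why: Two-fold Williamson ether synthesis, in which each phenoxide takes up one molecule of benzyl bromide (two molecules of 6 per molecule of 5), with K2CO3 in DMF favouring O- over C-benzylation, gives a protecting group that tolerates strong base and leaves under neutral hydrogenolysis.

Step 5
Reactants: 7 1,3-bis(benzyloxy)-5-methoxy-2-methylbenzene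
Product: 9 2,4-bis(benzyloxy)-6-methoxy-3-methylbenzaldehyde, via iminium chloride 8 (not isolated)
Conditions: POCl3, DMF, 0 → 60 °C; then H2O, rt
Reagents that add atoms: N,N-dimethylformamide, CN(C)C=O; water, O
Why: Vilsmeier–Haack formylation can only attack the two symmetry-equivalent free ring carbons (each between OBn and OMe), so one aldehyde is expected after hydrolysis of the iminium salt.

Step 6
Reactants: 9 2,4-bis(benzyloxy)-6-methoxy-3-methylbenzaldehyde
Product: 10 [2,4-bis(benzyloxy)-6-methoxy-3-methylphenyl]methanol
Conditions: NaBH4, THF/MeOH, 0 °C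
Reagents that add atoms: none
Why: Hydride reduction of the aldehyde by NaBH4 is chemoselective because no other reducible group is present.

Step 7
Reactants: 10 [2,4-bis(benzyloxy)-6-methoxy-3-methylphenyl]methanol
Product: 12 1,3-bis(benzyloxy)-4-(chloromethyl)-5-methoxy-2-methylbenzene (2,4-bis(benzyloxy)-6-methoxy-3-methylbenzyl chloride), via benzylic mesylate 11 (not isolated)
Conditions: MsCl, Et3N, CH2Cl2, −10 → 0 °C; cold aqueous wash, used at once without chromatography
Reagents that add atoms: methanesulfonyl chloride, CS(=O)(=O)Cl
Why: Mesylation followed by chloride displacement in the flask, which is fast for a trialkoxy-stabilised benzylic centre, should give the chloride under basic conditions that spare the benzyl ethers.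

Step 8
Reactants: 13 4-hydroxy-6-methyl-2H-pyran-2-one (triacetic acid lactone); 12 2,4-bis(benzyloxy)-6-methoxy-3-methylbenzyl chloride
Product: 15 6-{2-[2,4-bis(benzyloxy)-6-methoxy-3-methylphenyl]ethyl}-4-hydroxy-2H-pyran-2-one, via dilithio dianion 14 (not isolated)
Conditions: LiN(i-Pr)2 (2.3 equiv), THF/DMPU, −78 °C; then 12, −78 → −20 °C; then 1 M HCl
Reagents that add atoms: none
Why: Dianion alkylation of triacetic acid lactone takes place at the more basic terminal carbanion of the 6-methyl group (SN2 on the benzylic chloride), while the 4-oxygen stays protected as its lithium salt.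

Step 9
Reactants: 15 6-{2-[2,4-bis(benzyloxy)-6-methoxy-3-methylphenyl]ethyl}-4-hydroxy-2H-pyran-2-one
Product: 17 3-acetyl-6-{2-[2,4-bis(benzyloxy)-6-methoxy-3-methylphenyl]ethyl}-4-hydroxy-2H-pyran-2-one, via 4-O-acetyl pyrone 16 (not isolated)
Conditions: AcOH, DCC, DMAP (0.3 equiv), toluene, rt; then 90 °C
Reagents that add atoms: acetic acid, CC(=O)O
Why: Carbodiimide esterification of the 4-OH followed by DMAP-mediated O-to-C acyl migration (a Fries-type 1,3-shift) to the nucleophilic C3 should give the chelated 3-acetyl-4-hydroxy-2-pyrone, as in the acylation of triacetic acid lactone itself.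

Step 10
Reactants: 17 3-acetyl-6-{2-[2,4-bis(benzyloxy)-6-methoxy-3-methylphenyl]ethyl}-4-hydroxy-2H-pyran-2-one
Product: 18 3-acetyl-6-{2-[2,4-bis(benzyloxy)-6-methoxy-3-methylphenyl]ethyl}-4-methoxy-2H-pyran-2-one
Conditions: Me2SO4, K2CO3, acetone, reflux
Reagents that add atoms: dimethyl sulfate, COS(=O)(=O)OC
Why: Williamson-type O-methylation of the acidic tricarbonyl enol is expected at the 4-oxygen, which keeps the 2-pyrone conjugation as in the methyl ether of dehydroacetic acid, and no other acidic OH is present.

Step 11
Reactants: 18 3-acetyl-6-{2-[2,4-bis(benzyloxy)-6-methoxy-3-methylphenyl]ethyl}-4-methoxy-2H-pyran-2-one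
Product: 20 1-(3-{[2,4-bis(benzyloxy)-6-methoxy-3-methylphenyl]methyl}-2,4-dihydroxy-6-methoxyphenyl)ethan-1-one, via ring-opened keto ester 19 (not isolated)
Conditions: Mg(OMe)2 (excess), MeOH, reflux; then 1 M HCl
Reagents that add atoms: none
Why: Proposed new method: methoxide adds to the lactone carbonyl (pyrone C2) of 18 and acyl–oxygen cleavage gives keto ester 19, whose C6 enolate (the methylene between the C5 ketone and the benzylic CH2) attacks the ester carbon in a Claisen condensation, methanol is expelled and the cyclic trione enolises to aromatic ring A, so that the ring A C4–C5 bond is formed. The closest known reaction type is the Mg(OMe)2-mediated ring opening and Claisen recyclisation of 6-(2-oxoalkyl)-4-hydroxy-2-pyrones to acylphloroglucinols; the difference here is that the nucleophilic carbon is a singly activated ketone methylene and the acetyl group is already carried by the enol ether. Ring A closes in a 6-(enolendo)-exo-trig mode and no stereocentre is created. The step needs C-acylation of the ester by C6 instead of aldol closure of C6 onto the acetyl carbonyl, aldol attack of the acetyl methyl on the C5 ketone, or retro-Claisen loss of the acetyl group. This should be secured by the ester-cis-to-chain geometry left by lactone opening, by magnesium chelation of the acetyl–ester pair (the acetyl oxygen becomes the enolate terminus of the C4-deprotonated chelate and stops being an acceptor, while the ester stays electrophilic), and by the irreversible exit as the magnesium phenolate of the chelated o-hydroxyacetophenone. The C3 methoxy group of 19 sits on a vinylogous ester carbon, can exchange only with methoxide, and becomes the C1 methyl ether of ring A without any phenol differentiation.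

Step 12
Reactants: 20 1-(3-{[2,4-bis(benzyloxy)-6-methoxy-3-methylphenyl]methyl}-2,4-dihydroxy-6-methoxyphenyl)ethan-1-one
Product: 21 1-{3-[(2,4-dihydroxy-6-methoxy-3-methylphenyl)methyl]-2,4-dihydroxy-6-methoxyphenyl}ethan-1-one
Conditions: H2 (1 atm), 10% Pd/C, EtOAc/MeOH, rt
Reagents that add atoms: none
Why: Catalytic hydrogenolysis should cleave both benzyl ethers under neutral conditions, and the hydrogen-bonded aryl ketone and the diarylmethane are expected to survive at ambient pressure.

Step 13
Reactants: 21 1-{3-[(2,4-dihydroxy-6-methoxy-3-methylphenyl)methyl]-2,4-dihydroxy-6-methoxyphenyl}ethan-1-one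
Product: 22 1-{3-[(3-acetyl-4,6-dihydroxy-2-methoxy-5-methylphenyl)methyl]-2,4-dihydroxy-6-methoxyphenyl}ethan-1-one (target)
Conditions: Ac2O (1.05 equiv), BF3·OEt2, 1,4-dioxane, 0 °C → rt; then H2O/MeOH, 40 °C
Reagents that add atoms: acetic anhydride, CC(=O)OC(C)=O
Why: Friedel–Crafts acylation should go to C5' of ring B, an unacylated phloroglucinol-type ring with one free carbon that is far more nucleophilic than the acetyl-deactivated ring A, so one equivalent of anhydride is expected to acetylate that position only.

**Compound list**

1 | 5-methoxybenzene-1,3-diol (5-methoxyresorcinol) | COc1cc(O)cc(O)c1 | starting material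
2 | 1-methoxy-3,5-bis(methoxymethoxy)benzene | COCOc1cc(OC)cc(OCOC)c1 | intermediate
3 | [4-methoxy-2,6-bis(methoxymethoxy)phenyl]lithium (formed in the flask, not isolated) | [Li]c1c(OCOC)cc(OC)cc1OCOC | intermediate
4 | 5-methoxy-1,3-bis(methoxymethoxy)-2-methylbenzene | COCOc1cc(OC)cc(OCOC)c1C | intermediate
5 | 5-methoxy-2-methylbenzene-1,3-diol | COc1cc(O)c(C)c(O)c1 | intermediate
6 | benzyl bromide | BrCc1ccccc1 | starting material
7 | 1,3-bis(benzyloxy)-5-methoxy-2-methylbenzene | COc1cc(OCc2ccccc2)c(C)c(OCc2ccccc2)c1 | intermediate
8 | N-{[2,4-bis(benzyloxy)-6-methoxy-3-methylphenyl]methylidene}-N-methylmethanaminium chloride (formed in the flask, not isolated) | COc1cc(OCc2ccccc2)c(C)c(OCc2ccccc2)c1C=[N+](C)C.[Cl-] | intermediate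
9 | 2,4-bis(benzyloxy)-6-methoxy-3-methylbenzaldehyde | COc1cc(OCc2ccccc2)c(C)c(OCc2ccccc2)c1C=O | intermediate
10 | [2,4-bis(benzyloxy)-6-methoxy-3-methylphenyl]methanol | COc1cc(OCc2ccccc2)c(C)c(OCc2ccccc2)c1CO | intermediate
11 | [2,4-bis(benzyloxy)-6-methoxy-3-methylphenyl]methyl methanesulfonate (formed in the flask, not isolated) | COc1cc(OCc2ccccc2)c(C)c(OCc2ccccc2)c1COS(C)(=O)=O | intermediate
12 | 1,3-bis(benzyloxy)-4-(chloromethyl)-5-methoxy-2-methylbenzene | COc1cc(OCc2ccccc2)c(C)c(OCc2ccccc2)c1CCl | intermediate
13 | 4-hydroxy-6-methyl-2H-pyran-2-one (triacetic acid lactone) | CC1=CC(O)=CC(=O)O1 | starting material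
14 | dilithio dianion of 13, lithium 6-(lithiomethyl)-2-oxo-2H-pyran-4-olate (formed in the flask, not isolated) | [Li]CC1=CC(O[Li])=CC(=O)O1 | intermediate
15 | 6-{2-[2,4-bis(benzyloxy)-6-methoxy-3-methylphenyl]ethyl}-4-hydroxy-2H-pyran-2-one | COc1cc(OCc2ccccc2)c(C)c(OCc2ccccc2)c1CCC1=CC(O)=CC(=O)O1 | intermediate
16 | 6-{2-[2,4-bis(benzyloxy)-6-methoxy-3-methylphenyl]ethyl}-2-oxo-2H-pyran-4-yl acetate (formed in the flask, not isolated) | COc1cc(OCc2ccccc2)c(C)c(OCc2ccccc2)c1CCC1=CC(OC(C)=O)=CC(=O)O1 | intermediate
17 | 3-acetyl-6-{2-[2,4-bis(benzyloxy)-6-methoxy-3-methylphenyl]ethyl}-4-hydroxy-2H-pyran-2-one | CC(=O)C1=C(O)C=C(CCc2c(OCc3ccccc3)c(C)c(OCc3ccccc3)cc2OC)OC1=O | intermediate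
18 | 3-acetyl-6-{2-[2,4-bis(benzyloxy)-6-methoxy-3-methylphenyl]ethyl}-4-methoxy-2H-pyran-2-one | CC(=O)C1=C(OC)C=C(CCc2c(OCc3ccccc3)c(C)c(OCc3ccccc3)cc2OC)OC1=O | intermediate
19 | methyl (2E)-2-acetyl-7-[2,4-bis(benzyloxy)-6-methoxy-3-methylphenyl]-3-methoxy-5-oxohept-2-enoate (formed in the flask, not isolated) | COC(=O)\C(C(C)=O)=C(/CC(=O)CCc1c(OCc2ccccc2)c(C)c(OCc2ccccc2)cc1OC)OC | intermediate
20 | 1-(3-{[2,4-bis(benzyloxy)-6-methoxy-3-methylphenyl]methyl}-2,4-dihydroxy-6-methoxyphenyl)ethan-1-one | COc1cc(O)c(Cc2c(OCc3ccccc3)c(C)c(OCc3ccccc3)cc2OC)c(O)c1C(C)=O | intermediate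
21 | 1-{3-[(2,4-dihydroxy-6-methoxy-3-methylphenyl)methyl]-2,4-dihydroxy-6-methoxyphenyl}ethan-1-one | COc1cc(O)c(Cc2c(O)c(C)c(O)cc2OC)c(O)c1C(C)=O | intermediate
22 | 1-{3-[(3-acetyl-4,6-dihydroxy-2-methoxy-5-methylphenyl)methyl]-2,4-dihydroxy-6-methoxyphenyl}ethan-1-one | COc1cc(O)c(Cc2c(O)c(C)c(O)c(C(C)=O)c2OC)c(O)c1C(C)=O | target

**Step count and risks**

Total step count: 13. Longest linear sequence: 13 steps (1 to 22); triacetic acid lactone 13 enters at step 8.

Steps most likely to fail:

1. Step 11 (proposed new method). After ring opening, the more acidic C4 methylene of 19 is deprotonated first. The resulting chelated dienolate can lose the inherited alkene geometry, so aldol closures onto the acetyl carbonyl or by the acetyl methyl may overtake the Claisen closure. Alternatively, the opened ester may simply relactonise and stall. The fallback uses known chemistry, sets out from benzylic alcohol 10 and 5-methoxyresorcinol 1, and returns at 20. Friedel–Crafts acetylation of 1 (Ac2O, BF3·OEt2) would give 1-(2,4-dihydroxy-6-methoxyphenyl)ethan-1-one F1 after separation from its regioisomer. Acid-catalysed Friedel–Crafts benzylation of F1 with 10 (catalytic TsOH, 1,4-dioxane, rt) then proceeds through the trialkoxy-stabilised benzylic cation; C-benzylation of acylphloroglucinols by electron-rich benzylic alcohols is an established reaction type. It should alkylate the carbon between the two phenols of F1 and give 20, with the isomer benzylated next to the methoxy group removed by chromatography.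

2. Step 13. Under the Lewis acid, ipso-protonation of the very electron-rich ring B can cleave or scramble the diarylmethane bridge. O-acetylation or a second C-acylation on ring A can also consume the anhydride. The fallback sets out from 21 and returns at 22. A Houben–Hoesch reaction (MeCN, ZnCl2, HCl gas, Et2O, 0 °C) uses a nitrilium electrophile that does not acylate oxygen and reacts only with the most nucleophilic ring. It would give 1-{3-[(3-acetyl-2,6-dihydroxy-4-methoxyphenyl)methyl]-4,6-dihydroxy-2-methoxy-5-methylphenyl}ethan-1-iminium chloride F2, which is expected to precipitate and so be protected from further reaction. Warming F2 in water hydrolyses the iminium group to the acetyl group of 22.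

3. Step 8. The trialkoxybenzylic chloride 12 can ionise and self-condense before it meets the sparingly soluble dianion, and proton transfer can quench the dianion. The fallback sets out from aldehyde 9 and lactone 13 and returns at 15. Aldol addition of dianion 14 to 9 (THF/DMPU, −78 °C) would give racemic 6-{2-[2,4-bis(benzyloxy)-6-methoxy-3-methylphenyl]-2-hydroxyethyl}-4-hydroxy-2H-pyran-2-one F3. Ionic hydrogenation of its electron-rich benzylic alcohol (Et3SiH, TFA, CH2Cl2, 0 °C) removes the hydroxyl group and the stereocentre and gives 15, with no benzylic halide needed.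

**Further compounds**

F1 | step 11 | 1-(2,4-dihydroxy-6-methoxyphenyl)ethan-1-one | COc1cc(O)cc(O)c1C(C)=O
F2 | step 13 | 1-{3-[(3-acetyl-2,6-dihydroxy-4-methoxyphenyl)methyl]-4,6-dihydroxy-2-methoxy-5-methylphenyl}ethan-1-iminium chloride | COc1cc(O)c(Cc2c(O)c(C)c(O)c(C(C)=[NH2+])c2OC)c(O)c1C(C)=O.[Cl-]
F3 | step 8 | rac-6-{2-[2,4-bis(benzyloxy)-6-methoxy-3-methylphenyl]-2-hydroxyethyl}-4-hydroxy-2H-pyran-2-one | COc1cc(OCc2ccccc2)c(C)c(OCc2ccccc2)c1C(O)CC1=CC(O)=CC(=O)O1
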